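Triacontan-30-olide is a 31-membered lactone ring with no handle apart from the ester. The key step exploits its unfunctionalised C12–C13 methylene pair (C1 = lactone carbonyl), where the C1–C12 acyl arm meets the C13–C30 alkoxy arm. A sulfonyl group is placed between C12 and C13, giving a 32-membered thialactone S,S-dioxide with chlorine on C13. This precursor is built regiospecifically from 12-sulfanyldodecanoic acid, 18-bromooctadecanal and HCl, then oxidised and cyclised through its cesium carboxylate. Ramberg–Bäcklund reaction expels SO2, forms C12=C13 and contracts the ring to 31 members in one operation; hydrogenation finishes the synthesis.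

Key step: step 5

Remark on locants: C1–C30 count along the chain from the lactone carbonyl (C1) to the OCH2 carbon (C30). Ring names count the ring oxygen as position 1, so chain C12 and C13 are ring positions 13 and 15 in the 32-membered ring and 13 and 14 in the 31-membered ring.

Remark on materials: 12-sulfanyldodecanoic acid (12-mercaptododecanoic acid) is assumed to be a commercial compound.

Remark on isomers: the alkene formed in step 5 is expected as an E/Z mixture. It is carried under one number with the E isomer drawn, because step 6 removes the double bond.

Step 1
Reactants: 1 octadecane-1,18-diol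
Product: 2 18-bromooctadecan-1-ol
Conditions: 48% aq HBr (1.2 equiv), toluene, reflux
Reagents that add atoms: hydrogen bromide, Br
Why: Monobromination of an α,ω-diol with aqueous HBr in refluxing toluene (SN2 displacement of the protonated hydroxyl) is an established desymmetrisation, and residual diol and dibromide are easily separated from the bromo alcohol.

Step 2
Reactants: 2 18-bromooctadecan-1-ol
Product: 3 18-bromooctadecanal
Conditions: PhI(OAc)2 (1.1 equiv), TEMPO (2,2,6,6-tetramethylpiperidin-1-oxyl, 10 mol%), CH2Cl2, rt
Reagents that add atoms: none
Why: The oxoammonium-mediated TEMPO/PhI(OAc)2 oxidation of a primary alcohol stops at the aldehyde without over-oxidation and leaves the primary C–Br bond untouched.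

Step 3
Reactants: 3 18-bromooctadecanal; 4 12-sulfanyldodecanoic acid
Product: 6 12-[(18-bromo-1-chlorooctadecyl)sulfonyl]dodecanoic acid (racemic), via α-chloro sulfide 5 (not isolated)
Conditions: HCl (g), anhydrous CaCl2, CH2Cl2, −15 °C; Ar purge of excess HCl; then mCPBA (2.5 equiv, as dried CH2Cl2 solution), 0 °C to rt
Reagents that add atoms: hydrogen chloride, Cl; 3-chloroperbenzoic acid (mCPBA), O=C(OO)c1cccc(Cl)c1
Why: Condensation of a thiol with an aldehyde under dry HCl (hemithioacetal, thionium ion, chloride capture) is the classical regiospecific synthesis of α-chloroalkyl sulfides and places chlorine only on the former aldehyde carbon (chain C13), and peracid oxidation of the moisture-sensitive chloro sulfide in the same flask gives the stable α-chloro sulfone; the carboxylic acid and the primary bromide tolerate both reagents, and the CHCl centre is formed without control (racemic) because step 5 destroys it.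

Step 4
Reactants: 6 12-[(18-bromo-1-chlorooctadecyl)sulfonyl]dodecanoic acid
Product: 7 15-chloro-1-oxa-14-thiacyclodotriacontan-2-one 14,14-dioxide (racemic)
Conditions: 6 in DMF added by syringe pump over 12 h to Cs2CO3 (0.6 equiv) in DMF, 50 °C, final ca. 2 mM
Reagents that add atoms: none
Why: Macrolactonisation by intramolecular SN2 O-alkylation of a cesium carboxylate with a primary bromide under high dilution is a reliable closure of large rings (here the 32-membered ring, exo-tet), and the α-chloro sulfone is a spectator because substitution at a carbon α to a sulfonyl group is extremely slow and carbonate or carboxylate is too weak a base to start the Ramberg–Bäcklund reaction.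

Step 5
Reactants: 7 15-chloro-1-oxa-14-thiacyclodotriacontan-2-one 14,14-dioxide
Product: 9 oxacyclohentriacont-13-en-2-one (triacont-12-en-30-olide as an E/Z mixture; E drawn), via episulfone 8 (not isolated)
Conditions: KOtBu (2.5 equiv), THF (5 mM), −78 °C to 0 °C
Reagents that add atoms: none
Why: KOtBu removes a proton from C12, the sulfone α-carbon that carries no chlorine (the more acidic C13–H can also be removed, but that carbanion cannot cyclise and is reprotonated), the C12 carbanion displaces chloride from C13 in a 1,3-elimination to give episulfone 8, and 8 loses SO2 cheletropically to leave the C12=C13 alkene. This is the Ramberg–Bäcklund reaction of a preformed α-chloro sulfone, a reaction type established for medium and large rings. The thiirane 1,1-dioxide ring closes in a 3-exo-tet mode, whereas the 31-membered lactone ring is not closed end to end but arises by contraction of the 32-membered ring already closed in step 4. No lasting stereocentre is created: the CHCl centre disappears, the two episulfone carbons are transient, and the alkene geometry (E expected to predominate with this strong base through epimerisation of the cis episulfone) is irrelevant because step 6 saturates the double bond. The selectivity needed is chemoselectivity for sulfone α-deprotonation over attack on the lactone, which the bulky non-nucleophilic alkoxide, the low temperature and the high dilution (against intermolecular Claisen condensation of any lactone enolate) should secure; the site of productive deprotonation is dictated by the position of chlorine, fixed in step 3.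

Step 6
Reactants: 9 oxacyclohentriacont-13-en-2-one (E/Z mixture)
Product: 10 oxacyclohentriacontan-2-one (triacontan-30-olide)
Conditions: H2 (1 atm), Pd/C (10 wt% Pd on carbon), EtOAc, rt
Reagents that add atoms: none
Why: Catalytic hydrogenation over Pd/C saturates the isolated 1,2-disubstituted alkene of either geometry without touching the lactone, so both isomers converge on the single achiral target.

Compound list
1 | octadecane-1,18-diol | OCCCCCCCCCCCCCCCCCCO | starting material
2 | 18-bromooctadecan-1-ol | OCCCCCCCCCCCCCCCCCCBr | intermediate
3 | 18-bromooctadecanal | O=CCCCCCCCCCCCCCCCCCBr | intermediate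
4 | 12-sulfanyldodecanoic acid (12-mercaptododecanoic acid) | OC(=O)CCCCCCCCCCCS | starting material
5 | 12-[(18-bromo-1-chlorooctadecyl)sulfanyl]dodecanoic acid (racemic; not isolated) | OC(=O)CCCCCCCCCCCSC(Cl)CCCCCCCCCCCCCCCCCBr | intermediate
6 | 12-[(18-bromo-1-chlorooctadecyl)sulfonyl]dodecanoic acid (racemic) | OC(=O)CCCCCCCCCCCS(=O)(=O)C(Cl)CCCCCCCCCCCCCCCCCBr | intermediate
7 | 15-chloro-1-oxa-14-thiacyclodotriacontan-2-one 14,14-dioxide (racemic) | O=C1CCCCCCCCCCCS(=O)(=O)C(Cl)CCCCCCCCCCCCCCCCCO1 | intermediate
8 | 13-oxa-32-thiabicyclo[29.1.0]dotriacontan-12-one 32,32-dioxide (episulfone across chain C12–C13; cis/trans mixture, each racemic; trans isomer drawn as one enantiomer; not isolated) | O=C1CCCCCCCCCC[C@H]2[C@H](CCCCCCCCCCCCCCCCCO1)S2(=O)=O | intermediate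
9 | oxacyclohentriacont-13-en-2-one, that is triacont-12-en-30-olide (E and Z mixture, E isomer drawn) | O=C1CCCCCCCCCC/C=C/CCCCCCCCCCCCCCCCCO1 | intermediate
10 | oxacyclohentriacontan-2-one (triacontan-30-olide) | O=C1CCCCCCCCCCCCCCCCCCCCCCCCCCCCCO1 | target

Total step count: 6
Longest linear sequence: 6 steps (1 → 2 → 3 → 6 → 7 → 9 → 10)

Steps most likely to fail

Step 5. What may go wrong: attack of the alkoxide on the lactone (ring opening, or enolisation followed by intermolecular Claisen-type condensation), or decomposition of the α-chloro carbanion faster than episulfone closure. Fallback: the C12=C13 bond would be made in the open chain by a Wittig reaction and the ring closed afterwards by carboxylate alkylation, so that no strong base meets the lactone. The fallback sets out from 3. Commercial 12-bromododecanoic acid heated with PPh3 in MeCN should give (11-carboxyundecyl)triphenylphosphonium bromide F1. The ylide carboxylate generated from F1 (NaN(SiMe3)2, 2.1 equiv, THF, −78 °C) should add to 3 and give, Z-selectively as expected for an unstabilised ylide, (12Z)-30-bromotriacont-12-enoic acid F2. Slow addition of F2 to Cs2CO3 in DMF at 50 °C under high dilution should close the ring by O-alkylation of the cesium carboxylate and give (13Z)-oxacyclohentriacont-13-en-2-one F3. Hydrogenation of F3 under the conditions of step 6 rejoins the route at 10.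

Step 3. What may go wrong: competition of the free carboxyl group with chloride for the thionium ion, hydrolysis or loss of HCl from the chloro sulfide before it is oxidised, and a difficult separation of the product acid from the acidic peracid residue. Fallback: the carboxyl group would be masked as its methyl ester, so that every intermediate is neutral and can be washed with aqueous NaHCO3, and unmasked under acidic conditions that the chloro sulfone and the bromide tolerate. The fallback sets out from 4. Fischer esterification (MeOH, cat. H2SO4, reflux, Ar) should give methyl 12-sulfanyldodecanoate F4. Condensation of F4 with 3 under dry HCl as in step 3 should give methyl 12-[(18-bromo-1-chlorooctadecyl)sulfanyl]dodecanoate F5, which would be oxidised without purification by mCPBA to methyl 12-[(18-bromo-1-chlorooctadecyl)sulfonyl]dodecanoate F6. Acid hydrolysis of F6 (48% aq HBr, AcOH, 90 °C; HBr is chosen so that the primary bromide is not exchanged) rejoins the route at 6.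

Step 4. What may go wrong: intermolecular O-alkylation outruns ring closure (linear oligomers, cyclic dimer), or carbonate-mediated alkylation occurs at the CHCl carbon. Fallback: the ester would be formed first as an open-chain bond and the 32-membered ring closed at sulfur by fast thiolate alkylation, at the price of an unselective chlorination. The fallback sets out from 2. DCC/DMAP esterification of 2 with commercial 12-bromododecanoic acid in CH2Cl2 should give 18-bromooctadecyl 12-bromododecanoate F7. Simultaneous slow addition of F7 and Na2S·9H2O to degassed DMF at 40 °C (final ca. 2 mM) should give 1-oxa-14-thiacyclodotriacontan-2-one F8 by double S-alkylation. NCS in CH2Cl2 should chlorinate either α-carbon and give 15-chloro-1-oxa-14-thiacyclodotriacontan-2-one F9 and 13-chloro-1-oxa-14-thiacyclodotriacontan-2-one F10, neither isolated. Oxidation of the crude pair with mCPBA should give 7 mixed with 13-chloro-1-oxa-14-thiacyclodotriacontan-2-one 14,14-dioxide F11. The route is rejoined at 7; F11 is carried along unseparated, because under the conditions of step 5 it collapses to the same episulfone 8 and alkene 9.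

Further compounds
F1 | step 5 | (11-carboxyundecyl)triphenylphosphonium bromide | OC(=O)CCCCCCCCCCC[P+](c1ccccc1)(c1ccccc1)c1ccccc1.[Br-]
F2 | step 5 | (12Z)-30-bromotriacont-12-enoic acid | OC(=O)CCCCCCCCCC/C=C\CCCCCCCCCCCCCCCCCBr
F3 | step 5 | (13Z)-oxacyclohentriacont-13-en-2-one | O=C1CCCCCCCCCC/C=C\CCCCCCCCCCCCCCCCCO1
F4 | step 3 | methyl 12-sulfanyldodecanoate | COC(=O)CCCCCCCCCCCS
F5 | step 3 | methyl 12-[(18-bromo-1-chlorooctadecyl)sulfanyl]dodecanoate (racemic) | COC(=O)CCCCCCCCCCCSC(Cl)CCCCCCCCCCCCCCCCCBr
F6 | step 3 | methyl 12-[(18-bromo-1-chlorooctadecyl)sulfonyl]dodecanoate (racemic) | COC(=O)CCCCCCCCCCCS(=O)(=O)C(Cl)CCCCCCCCCCCCCCCCCBr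
F7 | step 4 | 18-bromooctadecyl 12-bromododecanoate | BrCCCCCCCCCCCC(=O)OCCCCCCCCCCCCCCCCCCBr
F8 | step 4 | 1-oxa-14-thiacyclodotriacontan-2-one | O=C1CCCCCCCCCCCSCCCCCCCCCCCCCCCCCCO1
F9 | step 4 | 15-chloro-1-oxa-14-thiacyclodotriacontan-2-one (racemic) | O=C1CCCCCCCCCCCSC(Cl)CCCCCCCCCCCCCCCCCO1
F10 | step 4 | 13-chloro-1-oxa-14-thiacyclodotriacontan-2-one (racemic) | O=C1CCCCCCCCCCC(Cl)SCCCCCCCCCCCCCCCCCCO1
F11 | step 4 | 13-chloro-1-oxa-14-thiacyclodotriacontan-2-one 14,14-dioxide (racemic) | O=C1CCCCCCCCCCC(Cl)S(=O)(=O)CCCCCCCCCCCCCCCCCCO1
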